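**Retrosynthetic overview**
1. Target 21 is (12Z)-6α-acetoxylabda-12,14-diene-7β,8α-diol (labdane numbering; 5α-H, 9α-H, 10β-CH3). The 7β-OH is set last by reduction of a C7 ketone; the diene comes from Stille vinylation of a (12Z)-13-iodoalkene, made from a C12 lactol by Stork–Zhao olefination.
2. The C7 ketone drives all of ring B: 6α-O and 5α-H by reductive α-oxygenation of a Δ5-7-enone, 8α-OH by oxidation of its α'-dienolate.
3. Key disconnection C9–C10: enone 9 is the product of an oxido-accelerated, disrotatory 6π-electrocyclization of the trienolate of monocyclic dienone 6, run under a chiral ammonium counter-ion; 6 comes from β-homocyclocitral 3 and (Z)-vinyl iodide 2.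
4. Enabling feature: ring B carries its oxygens on C6–C7–C8 with C7 central; as a ketone, C7 acidifies C6–H and joins the ring A alkene C5=C10 and the alkene C8=C9 into the hexatriene C10=C5–C6=C7(O−)–C8=C9, whose termini are C9 and C10.
5. Ring order: ring A is bought with 3; ring B is closed in step 4; a temporary lactol ring (O8–C12) is closed in step 9 and opened in step 10.

Key step: step 4

Assumption: which pseudoenantiomeric ammonium salt gives the required (normal-labdane) series in step 4 cannot be predicted; both are to be tried, and the one that gives the drawn configuration is used.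

Step 1
Reactants: 1 3-[(tert-butyldimethylsilyl)oxy]propanal
Product: 2 (Z)-tert-butyl[(4-iodopent-3-en-1-yl)oxy]dimethylsilane
Conditions: [Ph3PCH2CH3]I, n-BuLi, THF, 25 °C; I2, −78 °C; NaN(SiMe3)2, −20 °C; then 1, −78 °C
Reagents that add atoms: ethyltriphenylphosphonium iodide CC[P+](c1ccccc1)(c1ccccc1)c1ccccc1.[I-]; iodine II
Why: Stork–Zhao olefination with the α-iodoethylidene ylide, whose kinetically formed cis-oxaphosphetane should place iodine cis to the alkyl chain (Z).

Step 2
Reactants: 2 (Z)-tert-butyl[(4-iodopent-3-en-1-yl)oxy]dimethylsilane; 3 (2,6,6-trimethylcyclohex-1-en-1-yl)acetaldehyde (β-homocyclocitral)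
Product: 5 (Z)-6-[(tert-butyldimethylsilyl)oxy]-3-methyl-1-(2,6,6-trimethylcyclohex-1-en-1-yl)hex-3-en-2-ol, via alkenylchromium dichloride 4 (not isolated)
Conditions: CrCl2, NiCl2 (cat.), DMSO/THF, 25 °C
Reagents that add atoms: none
Why: Nozaki–Hiyama–Kishi coupling, in which the non-basic alkenylchromium reagent should add 1,2 to the easily enolized β,γ-unsaturated aldehyde with retention of the Z geometry; the new carbinol centre (C7) forms without control and is erased in step 3.

Step 3
Reactants: 5 (Z)-6-[(tert-butyldimethylsilyl)oxy]-3-methyl-1-(2,6,6-trimethylcyclohex-1-en-1-yl)hex-3-en-2-ol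
Product: 6 (Z)-6-[(tert-butyldimethylsilyl)oxy]-3-methyl-1-(2,6,6-trimethylcyclohex-1-en-1-yl)hex-3-en-2-one
Conditions: Dess–Martin periodinane, pyridine, CH2Cl2, 0 °C
Reagents that add atoms: none
Why: Dess–Martin oxidation under buffered, near-neutral conditions, which should leave the Z-enone geometry and the β,γ-alkene in place.

Step 4
Reactants: 6 (Z)-6-[(tert-butyldimethylsilyl)oxy]-3-methyl-1-(2,6,6-trimethylcyclohex-1-en-1-yl)hex-3-en-2-one
Product: 9 12-[(tert-butyldimethylsilyl)oxy]-13,14,15,16-tetranor-8βH-labd-5-en-7-one, via trienolate 7 (not isolated), via bicyclic dienolate 8 (not isolated)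
Conditions: O-allyl-N-(9-anthracenylmethyl)cinchonidinium or -cinchoninium bromide (10 mol%, as the single pseudoenantiomer that forms 9), CsOH·H2O (30 mol%), toluene, −20 → 25 °C, Ar
Reagents that add atoms: none
Why: Proposed new method: hydroxide under phase transfer reversibly removes the doubly activated C6–H (α to the C7 ketone, allylic to C5=C10), and the resulting 3-oxidohexatriene 7 (C10=C5–C6=C7(O−)–C8=C9) should undergo a thermal disrotatory 6π-electrocyclization, strongly accelerated by the oxido group, to the cross-conjugated dienolate 8, which is protonated at C8 to the conjugated enone 9. The closest known reactions are the facile racemic electrocyclization of 3-oxidohexatrienes generated from cyclobutenones and alkenyllithiums and the enantioselective 6π-electrocyclization of 2-azapentadienyl anions under chiral ammonium phase-transfer catalysis; the same C9–C10 bond is the one made and broken in the previtamin D/provitamin D manifold. Ring B is closed in an all-carbon six-atom 6π disrotatory mode between the triene termini C9 and C10. The relative configuration follows from orbital symmetry: the C10 methyl (held cis to C6 because ring A ties C1 to C4) and the C11 methylene (cis to C7 in the Z-enone) are both inside groups of the helical triene and disrotation places them on the same face (10β-CH3, C11 β, 9α-H), the absolute configuration is to be set by the chiral ammonium counter-ion, which must discriminate the P and M helices of the ion-paired trienolate, and C8 is protonated under equilibrating conditions and is planarized again in step 5. The step needs periselectivity for ring closure over [1,7]-hydrogen shifts and over Z/E scrambling of the enone; this should be secured by the oxido acceleration, by the far higher kinetic acidity of C6–H than of the γ-hydrogens at C11, and by the irreversibility of the closure, which drains the reversibly formed trienolate.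

Step 5
Reactants: 9 12-[(tert-butyldimethylsilyl)oxy]-13,14,15,16-tetranor-8βH-labd-5-en-7-one
Product: 11 12-[(tert-butyldimethylsilyl)oxy]-8α-hydroxy-13,14,15,16-tetranorlabd-5-en-7-one, via potassium dienolate 10 (not isolated)
Conditions: KN(SiMe3)2, THF, −78 °C; 2-(phenylsulfonyl)-3-phenyloxaziridine, −78 °C; aq. NH4Cl
Reagents that add atoms: 2-(phenylsulfonyl)-3-phenyloxaziridine O=S(=O)(c1ccccc1)N1OC1c1ccccc1
Why: α'-Hydroxylation of the enone through its cross-conjugated dienolate (C8–H is the only enolizable hydrogen) with an N-sulfonyloxaziridine; oxygen should enter C8 from the α face, anti to the adjacent β side chain on C9 and to the 1,3-related β methyl on C10, giving 8α-OH/8β-CH3.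

Step 6
Reactants: 11 12-[(tert-butyldimethylsilyl)oxy]-8α-hydroxy-13,14,15,16-tetranorlabd-5-en-7-one
Product: 13 12-[(tert-butyldimethylsilyl)oxy]-6α,8α-dihydroxy-13,14,15,16-tetranorlabdan-7-one, via 6α-hydroperoxy ketone 12 (not isolated)
Conditions: Mn(dpm)3 (dpm = 2,2,6,6-tetramethylheptane-3,5-dionate, 10 mol%), PhSiH3, O2 (1 atm), i-PrOH/CH2Cl2, 0 °C; then P(OEt)3
Reagents that add atoms: dioxygen O=O
Why: Mukaiyama-type reductive α-hydroxylation of the enone (manganese hydride delivery to the β-carbon, then O2 capture at the α-carbon): hydrogen should enter C5 from the α face because the β face is screened by the C10 and C4β methyl groups (trans ring fusion), and oxygen should be captured at C6 from the same open face to give the equatorial 6α-oxygen, which is also the more stable epimer at this enolizable centre.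

Step 7
Reactants: 13 12-[(tert-butyldimethylsilyl)oxy]-6α,8α-dihydroxy-13,14,15,16-tetranorlabdan-7-one
Product: 14 6α-acetoxy-12-[(tert-butyldimethylsilyl)oxy]-8α-hydroxy-13,14,15,16-tetranorlabdan-7-one
Conditions: Ac2O, pyridine, 4-(dimethylamino)pyridine (cat.), CH2Cl2, 0 → 25 °C
Reagents that add atoms: acetic anhydride CC(=O)OC(C)=O
Why: Nucleophile-catalysed acetylation, which should take only the secondary C6 hydroxyl because the C8 hydroxyl is tertiary and C7 is still a ketone, so O6 and O7 are differentiated without protecting groups.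

Step 8
Reactants: 14 6α-acetoxy-12-[(tert-butyldimethylsilyl)oxy]-8α-hydroxy-13,14,15,16-tetranorlabdan-7-one
Product: 15 6α-acetoxy-8α,12-dihydroxy-13,14,15,16-tetranorlabdan-7-one
Conditions: HF·pyridine, pyridine, THF, 0 → 25 °C
Reagents that add atoms: none
Why: Fluoride cleavage of the primary silyl ether under buffered, non-basic conditions that should not disturb the α-acetoxy ketone.

Step 9
Reactants: 15 6α-acetoxy-8α,12-dihydroxy-13,14,15,16-tetranorlabdan-7-one
Product: 17 6α-acetoxy-8α,12-epoxy-12-hydroxy-13,14,15,16-tetranorlabdan-7-one, via hydroxy aldehyde 16 (not isolated)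
Conditions: (COCl)2, DMSO, CH2Cl2, −78 °C; Et3N, −78 → 0 °C
Reagents that add atoms: none
Why: Swern oxidation of the only oxidizable (primary) alcohol; the aldehyde should close onto the 8α-hydroxyl to the five-membered lactol only after the oxidant is consumed, so over-oxidation to the lactone is avoided.

Step 10
Reactants: 17 6α-acetoxy-8α,12-epoxy-12-hydroxy-13,14,15,16-tetranorlabdan-7-one
Product: 19 (12Z)-6α-acetoxy-8α-hydroxy-13-iodo-14,15-dinorlabd-12-en-7-one, via sodium alkoxide aldehyde 18 (not isolated)
Conditions: [Ph3PCH2CH3]I, n-BuLi, THF, 25 °C; I2, −78 °C; NaN(SiMe3)2, −20 °C (2 equiv of ylide); 17 treated with NaN(SiMe3)2 (1.0 equiv), THF, −78 °C, and added at once to the ylide at −78 °C; aq. NH4Cl at −78 °C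
Reagents that add atoms: ethyltriphenylphosphonium iodide CC[P+](c1ccccc1)(c1ccccc1)c1ccccc1.[I-]; iodine II
Why: Stork–Zhao olefination of the lactol through its ring-opened form: deprotonation of the lactol hydroxyl gives the sodium lactolate, which opens to the C8 alkoxide aldehyde 18 that the ylide traps, with iodine placed cis to C11 by the kinetic cis-oxaphosphetane; at −78 °C the hindered C7 ketone and the axial C6 hydrogen, flanked by the C4β and C10 methyl groups, should not be engaged.

Step 11
Reactants: 19 (12Z)-6α-acetoxy-8α-hydroxy-13-iodo-14,15-dinorlabd-12-en-7-one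
Product: 20 (12Z)-6α-acetoxy-8α-hydroxylabda-12,14-dien-7-one
Conditions: tributyl(vinyl)stannane, Pd2(dba)3 (2.5 mol%), AsPh3 (20 mol%), CuI (10 mol%), NMP, 25 → 40 °C
Reagents that add atoms: tributyl(vinyl)stannane C=C[Sn](CCCC)(CCCC)CCCC
Why: Stille coupling, which should proceed with retention of the alkenyl iodide geometry to the (12Z)-diene under neutral conditions that spare the α-acetoxy ketone and the free tertiary alcohol.

Step 12
Reactants: 20 (12Z)-6α-acetoxy-8α-hydroxylabda-12,14-dien-7-one
Product: 21 (12Z)-6α-acetoxylabda-12,14-diene-7β,8α-diol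
Conditions: Me4NBH(OAc)3, MeCN/AcOH (1:1), −30 → −20 °C
Reagents that add atoms: none
Why: Evans–Saksena hydroxyl-directed reduction, in which boron bound to the 8α-hydroxyl should deliver hydride to C7 on the α face (also the open axial trajectory, the β face being blocked by the axial C8 methyl) to give the equatorial 7β-alcohol trans to the C8 hydroxyl, while the acidic medium suppresses O6→O7 acetyl migration and leaves the diene untouched.

**Compound list**
1 | 3-[(tert-butyldimethylsilyl)oxy]propanal | O=CCCO[Si](C)(C)C(C)(C)C | starting material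
2 | (Z)-tert-butyl[(4-iodopent-3-en-1-yl)oxy]dimethylsilane | C/C(I)=C/CCO[Si](C)(C)C(C)(C)C | intermediate
3 | (2,6,6-trimethylcyclohex-1-en-1-yl)acetaldehyde (β-homocyclocitral) | O=CCC1=C(C)CCCC1(C)C | starting material
4 | (Z)-{5-[(tert-butyldimethylsilyl)oxy]pent-2-en-2-yl}chromium dichloride | C/C([Cr](Cl)Cl)=C/CCO[Si](C)(C)C(C)(C)C | intermediate (not isolated)
5 | (Z)-6-[(tert-butyldimethylsilyl)oxy]-3-methyl-1-(2,6,6-trimethylcyclohex-1-en-1-yl)hex-3-en-2-ol (racemic at the carbinol carbon) | CC1=C(CC(O)/C(C)=C\CCO[Si](C)(C)C(C)(C)C)C(C)(C)CCC1 | intermediate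
6 | (Z)-6-[(tert-butyldimethylsilyl)oxy]-3-methyl-1-(2,6,6-trimethylcyclohex-1-en-1-yl)hex-3-en-2-one | CC1=C(CC(=O)/C(C)=C\CCO[Si](C)(C)C(C)(C)C)C(C)(C)CCC1 | intermediate
7 | (1E,3Z)-6-[(tert-butyldimethylsilyl)oxy]-3-methyl-1-(2,6,6-trimethylcyclohex-1-en-1-yl)hexa-1,3-dien-2-olate (anion shown; counter-ion is the chiral ammonium cation) | CC1=C(/C=C(/[O-])\C(C)=C/CCO[Si](C)(C)C(C)(C)C)C(C)(C)CCC1 | intermediate (not isolated)
8 | 12-[(tert-butyldimethylsilyl)oxy]-13,14,15,16-tetranorlabda-5,7-dien-7-olate, 9α-H, 10β-CH3 (anion shown; counter-ion is the chiral ammonium cation) | CC(C)(C)[Si](C)(C)OCC[C@H]1C(C)=C([O-])C=C2C(C)(C)CCC[C@@]21C | intermediate (not isolated)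
9 | 12-[(tert-butyldimethylsilyl)oxy]-13,14,15,16-tetranor-8βH-labd-5-en-7-one (the 8α-methyl epimer is drawn; C8 is planarized in step 5) | CC(C)(C)[Si](C)(C)OCC[C@H]1[C@H](C)C(=O)C=C2C(C)(C)CCC[C@@]21C | intermediate
10 | potassium 12-[(tert-butyldimethylsilyl)oxy]-13,14,15,16-tetranorlabda-5,7-dien-7-olate | CC(C)(C)[Si](C)(C)OCC[C@H]1C(C)=C([O-])C=C2C(C)(C)CCC[C@@]21C.[K+] | intermediate (not isolated)
11 | 12-[(tert-butyldimethylsilyl)oxy]-8α-hydroxy-13,14,15,16-tetranorlabd-5-en-7-one | CC(C)(C)[Si](C)(C)OCC[C@H]1[C@](C)(O)C(=O)C=C2C(C)(C)CCC[C@@]21C | intermediate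
12 | 12-[(tert-butyldimethylsilyl)oxy]-6α-hydroperoxy-8α-hydroxy-13,14,15,16-tetranorlabdan-7-one | CC(C)(C)[Si](C)(C)OCC[C@H]1[C@](C)(O)C(=O)[C@H](OO)[C@H]2C(C)(C)CCC[C@@]21C | intermediate (not isolated)
13 | 12-[(tert-butyldimethylsilyl)oxy]-6α,8α-dihydroxy-13,14,15,16-tetranorlabdan-7-one | CC(C)(C)[Si](C)(C)OCC[C@H]1[C@](C)(O)C(=O)[C@H](O)[C@H]2C(C)(C)CCC[C@@]21C | intermediate
14 | 6α-acetoxy-12-[(tert-butyldimethylsilyl)oxy]-8α-hydroxy-13,14,15,16-tetranorlabdan-7-one | CC(C)(C)[Si](C)(C)OCC[C@H]1[C@](C)(O)C(=O)[C@H](OC(C)=O)[C@H]2C(C)(C)CCC[C@@]21C | intermediate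
15 | 6α-acetoxy-8α,12-dihydroxy-13,14,15,16-tetranorlabdan-7-one | OCC[C@H]1[C@](C)(O)C(=O)[C@H](OC(C)=O)[C@H]2C(C)(C)CCC[C@@]21C | intermediate
16 | 6α-acetoxy-8α-hydroxy-7-oxo-13,14,15,16-tetranorlabdan-12-al | O=CC[C@H]1[C@](C)(O)C(=O)[C@H](OC(C)=O)[C@H]2C(C)(C)CCC[C@@]21C | intermediate (not isolated)
17 | 6α-acetoxy-8α,12-epoxy-12-hydroxy-13,14,15,16-tetranorlabdan-7-one (lactol, both C12 epimers) | OC1C[C@H]2[C@](C)(O1)C(=O)[C@H](OC(C)=O)[C@H]3C(C)(C)CCC[C@@]32C | intermediate
18 | sodium 6α-acetoxy-7,12-dioxo-13,14,15,16-tetranorlabdan-8α-olate (ring-opened alkoxide aldehyde of lactol 17) | O=CC[C@H]1[C@](C)([O-])C(=O)[C@H](OC(C)=O)[C@H]2C(C)(C)CCC[C@@]21C.[Na+] | intermediate (not isolated)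
19 | (12Z)-6α-acetoxy-8α-hydroxy-13-iodo-14,15-dinorlabd-12-en-7-one | C/C(I)=C/C[C@H]1[C@](C)(O)C(=O)[C@H](OC(C)=O)[C@H]2C(C)(C)CCC[C@@]21C | intermediate
20 | (12Z)-6α-acetoxy-8α-hydroxylabda-12,14-dien-7-one | C=C/C(C)=C\C[C@H]1[C@](C)(O)C(=O)[C@H](OC(C)=O)[C@H]2C(C)(C)CCC[C@@]21C | intermediate
21 | (12Z)-6α-acetoxylabda-12,14-diene-7β,8α-diol (CNP0138393.1) | C=C/C(C)=C\C[C@H]1[C@](C)(O)[C@@H](O)[C@H](OC(C)=O)[C@H]2C(C)(C)CCC[C@@]21C | target

**Totals**
Total step count: 12. Longest linear sequence: 12 steps (1 → 2 → 5 → 6 → 9 → 11 → 13 → 14 → 15 → 17 → 19 → 20 → 21); aldehyde 3 enters in step 2.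

**Steps most likely to fail**

Step 4 (Proposed new method). What may go wrong: the chiral ammonium cation transfers its chirality poorly to the helical trienolate, so that ring closure proceeds with low enantioselectivity. Fallback, from 6 back to 9, by known chemistry: the closure is run without asymmetric induction and the enantiomers are separated. Dienone 6 with KOt-Bu (20 mol%) in t-BuOH/THF at 25 °C should cyclize through 7 (oxido-accelerated electrocyclization of 3-oxidohexatrienes is known in racemic form) to both dienolates, 8 and its mirror image, the ent-dienolate F1. Protonation gives 9 together with its antipode, the ent-enone F2. The racemate is treated in THF at −78 °C with lithiated (S)-N,S-dimethyl-S-phenylsulfoximine (n-BuLi), which adds 1,2 to the ketone. This gives two diastereomeric adducts, the β-hydroxysulfoximine F3 (from 9) and the β-hydroxysulfoximine F4 (from F2), which are separated by chromatography. Heating F3 in toluene at 110 °C reverses the addition and returns enantiopure 9.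

Step 6. What may go wrong: hydrogen delivery to C5, which lies between two quaternary carbons, is slow, so that conversion stalls or carbonyl reduction competes, or oxygen is captured at C6 without face selectivity. Fallback, from 11 back to 13: reduction and oxygenation are separated. Hydrogenation of 11 (H2, Pd/C, EtOAc; hydrogen from the α face) should give the saturated 5α-ketone, 12-[(tert-butyldimethylsilyl)oxy]-8α-hydroxy-13,14,15,16-tetranorlabdan-7-one F5. Me3SiOTf/Et3N (CH2Cl2, 0 °C) converts it into the Δ6 silyl enol ether with a silylated C8 hydroxyl, the bis(trimethylsilyl) derivative F6. Rubottom oxidation with dimethyldioxirane (acetone, −20 °C; α-face attack, silyl migration) gives the 6α,8α-bis(trimethylsilyloxy) ketone F7. Citric acid in methanol removes both trimethylsilyl groups and returns 13.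

Step 10. What may go wrong: the basic ylide or the C8 alkoxide enolizes C6 or transfers the acetyl group, or the ylide attacks the C7 ketone, and Z selectivity erodes. Fallback, from 17 back to 20: the olefination is done under neutral conditions with chlorine in place of iodine. Lactol 17 with 1,1,1-trichloroethane and CrCl2 in THF at 25 °C (Takai-type chromium-mediated haloalkenylation, expected to be Z-selective) should give (12Z)-6α-acetoxy-13-chloro-8α-hydroxy-14,15-dinorlabd-12-en-7-one, the vinyl chloride F8. Negishi coupling of F8 with vinylzinc bromide (Pd(P(t-Bu)3)2, THF/NMP, 50 °C; excess reagent for the free hydroxyl) gives diene 20.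

**Further compounds**
F1 | step 4 | ent-dienolate, mirror image of 8 (anion shown) | CC(C)(C)[Si](C)(C)OCC[C@@H]1C(C)=C([O-])C=C2C(C)(C)CCC[C@]21C
F2 | step 4 | ent-enone, mirror image of 9 | CC(C)(C)[Si](C)(C)OCC[C@@H]1[C@@H](C)C(=O)C=C2C(C)(C)CCC[C@]21C
F3 | step 4 | β-hydroxysulfoximine from 9 and (S)-N,S-dimethyl-S-phenylsulfoximine (new carbinol centre C7 undefined) | CC(C)(C)[Si](C)(C)OCC[C@H]1[C@H](C)C(O)(C[S@@](=O)(=NC)c3ccccc3)C=C2C(C)(C)CCC[C@@]21C
F4 | step 4 | β-hydroxysulfoximine from F2 and (S)-N,S-dimethyl-S-phenylsulfoximine (new carbinol centre C7 undefined) | CC(C)(C)[Si](C)(C)OCC[C@@H]1[C@@H](C)C(O)(C[S@@](=O)(=NC)c3ccccc3)C=C2C(C)(C)CCC[C@]21C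
F5 | step 6 | 12-[(tert-butyldimethylsilyl)oxy]-8α-hydroxy-13,14,15,16-tetranorlabdan-7-one | CC(C)(C)[Si](C)(C)OCC[C@H]1[C@](C)(O)C(=O)C[C@H]2C(C)(C)CCC[C@@]21C
F6 | step 6 | 12-[(tert-butyldimethylsilyl)oxy]-7,8α-bis(trimethylsilyloxy)-13,14,15,16-tetranorlabd-6-ene | CC(C)(C)[Si](C)(C)OCC[C@H]1[C@](C)(O[Si](C)(C)C)C(O[Si](C)(C)C)=C[C@H]2C(C)(C)CCC[C@@]21C
F7 | step 6 | 12-[(tert-butyldimethylsilyl)oxy]-6α,8α-bis(trimethylsilyloxy)-13,14,15,16-tetranorlabdan-7-one | CC(C)(C)[Si](C)(C)OCC[C@H]1[C@](C)(O[Si](C)(C)C)C(=O)[C@H](O[Si](C)(C)C)[C@H]2C(C)(C)CCC[C@@]21C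
F8 | step 10 | (12Z)-6α-acetoxy-13-chloro-8α-hydroxy-14,15-dinorlabd-12-en-7-one | C/C(Cl)=C/C[C@H]1[C@](C)(O)C(=O)[C@H](OC(C)=O)[C@H]2C(C)(C)CCC[C@@]21C
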